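**Retrosynthetic overview**

1. The target is the (2S)-flavanone. It is traced back, by loss of three MOM groups and an enantioselective copper hydride 1,4-reduction that sets C2, to the fully MOM-protected flavone.
2. Ring C of the flavone is cut at C4a–C4, C4–C3 and O1–C2 into an iodoarene, CO and an aryl acetylene. The feature used is that C4 is a single carbonyl carbon between C4a of ring A and the C3–C2(aryl) unit, and that ring A is a phloroglucinol with the same prenyl group at C6 and C8, so the two oxygens beside C4a (the future O1 and the C5 oxygen) are interchangeable.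
3. The iodoarene, 2-iodo-4,6-diprenylphloroglucinol, comes from phloroglucinol by tris-MOM protection, two directed lithiation–prenylations, deprotection and iodination. It is carried into the coupling as its triacetate, because the free iodotriol is very electron-rich and prone to lose iodine.
4. The acetylene comes from commercial 5-iodovanillin by MOM protection, Stille prenylation and Ohira–Bestmann homologation.
5. Rings A and B are bought as arenes; ring C is the only ring formed, in step 9.

Key step: step 9

Assumption: (S)-DTBM-SEGPHOS is written for step 11 on the premise that its copper hydride adds to the Re face of C2, by analogy with 3-substituted cyclohexenones; if a trial shows the opposite sense, the mirror-image ligand is used and nothing else changes.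

**Route**

Step 1
Reactants: 1 phloroglucinol (benzene-1,3,5-triol)
Product: 2 1,3,5-tris(methoxymethoxy)benzene
Conditions: NaH, MOMCl, DMF, 0 °C to rt
Reagents that add atoms: chloromethyl methyl ether, COCCl
Why: Triple Williamson O-alkylation of the phenoxides by the hard electrophile MOMCl should give the tris-acetal, whose OMOM groups then direct ortho-metalation.

Step 2
Reactants: 2 1,3,5-tris(methoxymethoxy)benzene; 3 1-bromo-3-methylbut-2-ene (prenyl bromide)
Product: 5 1,3,5-tris(methoxymethoxy)-2-(3-methylbut-2-enyl)benzene, via 2-lithio-1,3,5-tris(methoxymethoxy)benzene 4 (not isolated)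
Conditions: n-BuLi, THF, 0 °C; then prenyl bromide, −78 °C to rt
Reagents that add atoms: 1-bromo-3-methylbut-2-ene (3), CC(C)=CCBr
Why: Directed ortho-metalation removes the ring hydrogen between two chelating OMOM groups, and the aryllithium should attack prenyl bromide at its primary carbon (SN2), since the SN2′ path would build a quaternary centre.

Step 3
Reactants: 5 1,3,5-tris(methoxymethoxy)-2-(3-methylbut-2-enyl)benzene; 3 1-bromo-3-methylbut-2-ene
Product: 7 1,3,5-tris(methoxymethoxy)-2,4-bis(3-methylbut-2-enyl)benzene, via 4-lithio-1,3,5-tris(methoxymethoxy)-2-(3-methylbut-2-enyl)benzene 6 (not isolated)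
Conditions: n-BuLi, THF, 0 °C; then prenyl bromide, −78 °C to rt
Reagents that add atoms: 1-bromo-3-methylbut-2-ene (3), CC(C)=CCBr
Why: A second directed ortho-metalation at a position again flanked by two OMOM groups should outrun deprotonation of the benzylic–allylic CH2, and the mirror symmetry of 5 makes its two free ring positions identical.

Step 4
Reactants: 7 1,3,5-tris(methoxymethoxy)-2,4-bis(3-methylbut-2-enyl)benzene
Product: 8 2,4-bis(3-methylbut-2-enyl)benzene-1,3,5-triol
Conditions: 3 M aq. HCl, MeOH, 40 °C, argon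
Reagents that add atoms: none
Why: Acid-catalysed acetal exchange with methanol removes the three MOM groups as dimethoxymethane, and mild temperature with a stop at full conversion should keep the prenyl double bonds from being protonated and closing chromans.

Step 5
Reactants: 8 2,4-bis(3-methylbut-2-enyl)benzene-1,3,5-triol
Product: 10 2-iodo-4,6-bis(3-methylbut-2-enyl)benzene-1,3,5-triyl triacetate, via 2-iodo-4,6-bis(3-methylbut-2-enyl)benzene-1,3,5-triol 9 (not isolated)
Conditions: I2 (1.0 equiv, slow addition), NaHCO3, THF/H2O, 0 °C; extractive work-up; then Ac2O, pyridine, DMAP (cat.), CH2Cl2, 0 °C to rt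
Reagents that add atoms: iodine, II; acetic anhydride, CC(=O)OC(C)=O
Why: Electrophilic aromatic iodination of the phloroglucinol phenoxide at its only free ring carbon should be much faster than attack of iodine on a trisubstituted alkene, and immediate peracetylation converts the sensitive iodotriol into a less electron-rich aryl iodide that should be stable to handling.

Step 6
Reactants: 11 4-hydroxy-3-iodo-5-methoxybenzaldehyde (5-iodovanillin)
Product: 12 3-iodo-5-methoxy-4-(methoxymethoxy)benzaldehyde
Conditions: MOMCl, i-Pr2NEt, CH2Cl2, 0 °C to rt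
Reagents that add atoms: chloromethyl methyl ether, COCCl
Why: O-alkylation of the acidic para-formyl phenol gives the MOM ether, which is stable to the Stille, Ohira–Bestmann and amine/palladium conditions that follow.

Step 7
Reactants: 12 3-iodo-5-methoxy-4-(methoxymethoxy)benzaldehyde; 13 tributyl(3-methylbut-2-enyl)stannane
Product: 14 3-methoxy-4-(methoxymethoxy)-5-(3-methylbut-2-enyl)benzaldehyde
Conditions: Pd(PPh3)4 (5 mol %), DMF, 90 °C
Reagents that add atoms: tributyl(3-methylbut-2-enyl)stannane (13), CCCC[Sn](CCCC)(CCCC)CC=C(C)C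
Why: Stille coupling of the aryl iodide with the allylic stannane should deliver the linear prenyl arene, because the aryl(allyl)palladium intermediate eliminates reductively at the unhindered CH2 terminus, and the aldehyde is inert to the stannane without a Lewis acid.

Step 8
Reactants: 14 3-methoxy-4-(methoxymethoxy)-5-(3-methylbut-2-enyl)benzaldehyde
Product: 15 5-ethynyl-1-methoxy-2-(methoxymethoxy)-3-(3-methylbut-2-enyl)benzene
Conditions: dimethyl (1-diazo-2-oxopropyl)phosphonate, K2CO3, MeOH, rt
Reagents that add atoms: dimethyl (1-diazo-2-oxopropyl)phosphonate, COP(=O)(OC)C(=[N+]=[N-])C(C)=O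
Why: Ohira–Bestmann (Seyferth–Gilbert) homologation turns the aryl aldehyde into the terminal alkyne under mild basic conditions that leave the MOM ether and the prenyl group alone.

Step 9
Reactants: 10 2-iodo-4,6-bis(3-methylbut-2-enyl)benzene-1,3,5-triyl triacetate; 15 5-ethynyl-1-methoxy-2-(methoxymethoxy)-3-(3-methylbut-2-enyl)benzene; 16 carbon monoxide
Product: 19 5,7-dihydroxy-2-[3-methoxy-4-(methoxymethoxy)-5-(3-methylbut-2-enyl)phenyl]-6,8-bis(3-methylbut-2-enyl)chromen-4-one, via ynone triacetate 17 (not isolated), via ynone triol 18 (not isolated)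
Conditions: PdCl2(PPh3)2 (5 mol %), thiourea (5 mol %), dppp (5 mol %), CO (1 atm), DBU, Et2NH, 40 °C
Reagents that add atoms: carbon monoxide (16), [C-]#[O+]
Why: Zerovalent palladium, formed in the flask from PdCl2(PPh3)2, adds oxidatively to the C–I bond of 10 while it is still an electron-poor triacetate, CO inserts to give an aroyl palladium iodide, and amine-assisted coupling with the terminal alkyne 15 followed by reductive elimination gives ynone 17, forming C4a–C4 and C4–C3. Et2NH and DBU then aminolyse the three acetates to 18, and the amine adds reversibly to the ynone so that a phenoxide beside the ketone displaces it at C2, forming O1–C2. This is the known palladium-catalysed carbonylative annulation of ortho-iodophenol acetates with terminal aryl acetylenes to flavones. Ring C closes by a net 6-endo-dig oxa-Michael addition (addition–elimination through the β-amino enone), and no stereocentre is formed. The step needs flavone rather than aurone closure, which the secondary amine secures, and a single ring A regiochemistry, which is secured because the two oxygens flanking C4a and the prenyl groups at C6 and C8 are equivalent. The prenyl groups are meta to the iodide and cannot reach the aryl palladium centre for a Heck reaction, and the absence of copper disfavours direct alkynylation.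

Step 10
Reactants: 19 5,7-dihydroxy-2-[3-methoxy-4-(methoxymethoxy)-5-(3-methylbut-2-enyl)phenyl]-6,8-bis(3-methylbut-2-enyl)chromen-4-one
Product: 20 5,7-bis(methoxymethoxy)-2-[3-methoxy-4-(methoxymethoxy)-5-(3-methylbut-2-enyl)phenyl]-6,8-bis(3-methylbut-2-enyl)chromen-4-one
Conditions: NaH, MOMCl, DMF, 0 °C to rt
Reagents that add atoms: chloromethyl methyl ether, COCCl
Why: Deprotonation by NaH breaks the hydrogen bond of the C5 hydroxyl to the C4 carbonyl, so both phenoxides are O-alkylated, and protection removes the acidic protons that would quench the copper hydride and silane in step 11.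

Step 11
Reactants: 20 5,7-bis(methoxymethoxy)-2-[3-methoxy-4-(methoxymethoxy)-5-(3-methylbut-2-enyl)phenyl]-6,8-bis(3-methylbut-2-enyl)chromen-4-one
Product: 22 (2S)-5,7-bis(methoxymethoxy)-2-[3-methoxy-4-(methoxymethoxy)-5-(3-methylbut-2-enyl)phenyl]-6,8-bis(3-methylbut-2-enyl)chroman-4-one, via silyl enol ether 21 (not isolated)
Conditions: Cu(OAc)2·H2O (5 mol %), (S)-DTBM-SEGPHOS (5.5 mol %), (EtO)2MeSiH, toluene, 0 °C to rt; then 1 M aq. HCl, THF, 0 °C
Reagents that add atoms: none
Why: Copper hydride asymmetric conjugate reduction, known for 2-substituted chromen-4-ones: the (S)-DTBM-SEGPHOS-ligated copper hydride should add hydride to the Re face of C2 and so set 2S, the enolate is trapped on oxygen by the silane as 21 (which blocks over-reduction at C4 and ring opening) and is hydrolysed cold to the ketone, while the isolated trisubstituted prenyl double bonds, which hydrogenation with H2 would endanger, do not react with copper hydride.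

Step 12
Reactants: 22 (2S)-5,7-bis(methoxymethoxy)-2-[3-methoxy-4-(methoxymethoxy)-5-(3-methylbut-2-enyl)phenyl]-6,8-bis(3-methylbut-2-enyl)chroman-4-one
Product: 23 (2S)-5,7-dihydroxy-2-[4-hydroxy-3-methoxy-5-(3-methylbut-2-enyl)phenyl]-6,8-bis(3-methylbut-2-enyl)chroman-4-one (target)
Conditions: 3 M aq. HCl, MeOH, 50 °C, short reaction time
Reagents that add atoms: none
Why: Acid-catalysed acetal exchange removes the three MOM groups as dimethoxymethane, a standard final step for prenylated flavanones, and a short exposure at moderate temperature should neither open the pyranone ring (which would scramble C2) nor cyclise the prenyl groups onto the neighbouring phenols.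

**Compound list**

1 | phloroglucinol (benzene-1,3,5-triol) | Oc1cc(O)cc(O)c1 | starting material
2 | 1,3,5-tris(methoxymethoxy)benzene | COCOc1cc(OCOC)cc(OCOC)c1 | intermediate
3 | 1-bromo-3-methylbut-2-ene (prenyl bromide) | CC(C)=CCBr | starting material
4 | [2,4,6-tris(methoxymethoxy)phenyl]lithium | COCOc1cc(OCOC)c([Li])c(OCOC)c1 | intermediate
5 | 1,3,5-tris(methoxymethoxy)-2-(3-methylbut-2-enyl)benzene | COCOc1cc(OCOC)c(CC=C(C)C)c(OCOC)c1 | intermediate
6 | [2,4,6-tris(methoxymethoxy)-3-(3-methylbut-2-enyl)phenyl]lithium | COCOc1c([Li])c(OCOC)c(CC=C(C)C)c(OCOC)c1 | intermediate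
7 | 1,3,5-tris(methoxymethoxy)-2,4-bis(3-methylbut-2-enyl)benzene | COCOc1cc(OCOC)c(CC=C(C)C)c(OCOC)c1CC=C(C)C | intermediate
8 | 2,4-bis(3-methylbut-2-enyl)benzene-1,3,5-triol | Oc1cc(O)c(CC=C(C)C)c(O)c1CC=C(C)C | intermediate
9 | 2-iodo-4,6-bis(3-methylbut-2-enyl)benzene-1,3,5-triol | Oc1c(I)c(O)c(CC=C(C)C)c(O)c1CC=C(C)C | intermediate
10 | 2-iodo-4,6-bis(3-methylbut-2-enyl)benzene-1,3,5-triyl triacetate | CC(=O)Oc1c(I)c(OC(C)=O)c(CC=C(C)C)c(OC(C)=O)c1CC=C(C)C | intermediate
11 | 4-hydroxy-3-iodo-5-methoxybenzaldehyde (5-iodovanillin) | COc1cc(C=O)cc(I)c1O | starting material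
12 | 3-iodo-5-methoxy-4-(methoxymethoxy)benzaldehyde | COCOc1c(I)cc(C=O)cc1OC | intermediate
13 | tributyl(3-methylbut-2-enyl)stannane | CCCC[Sn](CCCC)(CCCC)CC=C(C)C | starting material
14 | 3-methoxy-4-(methoxymethoxy)-5-(3-methylbut-2-enyl)benzaldehyde | COCOc1c(CC=C(C)C)cc(C=O)cc1OC | intermediate
15 | 5-ethynyl-1-methoxy-2-(methoxymethoxy)-3-(3-methylbut-2-enyl)benzene | C#Cc1cc(OC)c(OCOC)c(CC=C(C)C)c1 | intermediate
16 | carbon monoxide | [C-]#[O+] | starting material
17 | 2-{3-[3-methoxy-4-(methoxymethoxy)-5-(3-methylbut-2-enyl)phenyl]prop-2-ynoyl}-4,6-bis(3-methylbut-2-enyl)benzene-1,3,5-triyl triacetate (ynone triacetate) | CC(=O)Oc1c(C(=O)C#Cc2cc(OC)c(OCOC)c(CC=C(C)C)c2)c(OC(C)=O)c(CC=C(C)C)c(OC(C)=O)c1CC=C(C)C | intermediate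
18 | 3-[3-methoxy-4-(methoxymethoxy)-5-(3-methylbut-2-enyl)phenyl]-1-[2,4,6-trihydroxy-3,5-bis(3-methylbut-2-enyl)phenyl]prop-2-yn-1-one (ynone triol) | Oc1c(C(=O)C#Cc2cc(OC)c(OCOC)c(CC=C(C)C)c2)c(O)c(CC=C(C)C)c(O)c1CC=C(C)C | intermediate
19 | 5,7-dihydroxy-2-[3-methoxy-4-(methoxymethoxy)-5-(3-methylbut-2-enyl)phenyl]-6,8-bis(3-methylbut-2-enyl)chromen-4-one | COCOc1c(OC)cc(-c2cc(=O)c3c(O)c(CC=C(C)C)c(O)c(CC=C(C)C)c3o2)cc1CC=C(C)C | intermediate
20 | 5,7-bis(methoxymethoxy)-2-[3-methoxy-4-(methoxymethoxy)-5-(3-methylbut-2-enyl)phenyl]-6,8-bis(3-methylbut-2-enyl)chromen-4-one | COCOc1c(OC)cc(-c2cc(=O)c3c(OCOC)c(CC=C(C)C)c(OCOC)c(CC=C(C)C)c3o2)cc1CC=C(C)C | intermediate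
21 | (2S)-4-{[diethoxy(methyl)silyl]oxy}-5,7-bis(methoxymethoxy)-2-[3-methoxy-4-(methoxymethoxy)-5-(3-methylbut-2-enyl)phenyl]-6,8-bis(3-methylbut-2-enyl)-2H-chromene (silyl enol ether) | COCOc1c(OC)cc([C@@H]2C=C(O[Si](C)(OCC)OCC)c3c(OCOC)c(CC=C(C)C)c(OCOC)c(CC=C(C)C)c3O2)cc1CC=C(C)C | intermediate
22 | (2S)-5,7-bis(methoxymethoxy)-2-[3-methoxy-4-(methoxymethoxy)-5-(3-methylbut-2-enyl)phenyl]-6,8-bis(3-methylbut-2-enyl)chroman-4-one | COCOc1c(OC)cc([C@@H]2CC(=O)c3c(OCOC)c(CC=C(C)C)c(OCOC)c(CC=C(C)C)c3O2)cc1CC=C(C)C | intermediate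
23 | (2S)-5,7-dihydroxy-2-[4-hydroxy-3-methoxy-5-(3-methylbut-2-enyl)phenyl]-6,8-bis(3-methylbut-2-enyl)chroman-4-one | COc1cc([C@@H]2CC(=O)c3c(O)c(CC=C(C)C)c(O)c(CC=C(C)C)c3O2)cc(CC=C(C)C)c1O | target

**Step count**

Total: 12 steps. Longest linear sequence: 9 steps (steps 1–5 and 9–12, from phloroglucinol); the acetylene branch (steps 6–8) joins at step 9.

**Steps most likely to fail, with fallbacks**

Step 9 (key step). Oxidative addition into an iodide flanked by two acyloxy groups may be slow. The acetates may be aminolysed too early, giving an electron-rich iodophenoxide that loses iodine reductively. Direct alkynylation without CO uptake, followed by benzofuran closure, or 5-exo closure to the aurone, may compete. The fallback builds the same three bonds stepwise with organolithium chemistry; it sets out from 7 and 15 and rejoins the route at 20. Alkyne 15 is deprotonated with n-BuLi in THF at −78 °C and formylated with DMF to give 3-[3-methoxy-4-(methoxymethoxy)-5-(3-methylbut-2-enyl)phenyl]prop-2-ynal F1. Compound 7 is lithiated at its last ring position (n-BuLi, THF, 0 °C) to [2,4,6-tris(methoxymethoxy)-3,5-bis(3-methylbut-2-enyl)phenyl]lithium F2, which adds to F1 at −78 °C to give the racemic propargylic alcohol F3. Oxidation with MnO2 in CH2Cl2 should give the tris-MOM ynone F4. Et2NH in EtOH at rt adds to the triple bond to give the β-(diethylamino)enone F5, which fixes the six-membered closure. Treatment with 3 M aq. HCl in MeOH at 40 °C then removes all four MOM groups and lets a freed ortho phenol displace the amine, giving 5,7-dihydroxy-2-[4-hydroxy-3-methoxy-5-(3-methylbut-2-enyl)phenyl]-6,8-bis(3-methylbut-2-enyl)chromen-4-one F6. Triple MOM protection (NaH, MOMCl, DMF) gives 20.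

Step 11. The electron-rich vinylogous-ester enone may react sluggishly with the copper hydride. Facial selectivity may be poor, the C4 carbonyl may be over-reduced, or the copper enolate may undergo β-elimination to the open chalcone, which erases C2. The fallback sets out from 20 and rejoins at 22 by racemic reduction and kinetic resolution. Conjugate reduction of 20 with LiBH(s-Bu)3 in THF at −78 °C, quenched cold with AcOH, should give the racemic flavanone F7. Asymmetric transfer hydrogenation with Cp*RhCl[(R,R)-TsDPEN] and HCO2H/Et3N in EtOAc at rt is expected to reduce the 2R enantiomer to the cis-(2R,4R)-flavan-4-ol F8. The slow-reacting (2S)-ketone 22 is then recovered by chromatography, at the cost of half the material.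

Step 5. Iodine may attack a prenyl double bond with participation of the neighbouring phenol (iodoetherification) in competition with ring iodination. The free iodotriol may also lose iodine or oxidise before it is acetylated. The fallback introduces iodine by metalation, before any phenol is free; it sets out from 7 and rejoins at 9. Lithiation of 7 (n-BuLi, THF, 0 °C) gives the same aryllithium, [2,4,6-tris(methoxymethoxy)-3,5-bis(3-methylbut-2-enyl)phenyl]lithium F2, which is quenched with I2 at −78 °C to give 2-iodo-1,3,5-tris(methoxymethoxy)-4,6-bis(3-methylbut-2-enyl)benzene F9. The MOM groups are then removed without Brønsted acid, which would risk protodeiodination: TMSOTf and 2,2′-bipyridyl in CH2Cl2 at 0 °C should convert F9 into the tris(trimethylsilyl) ether F10. Addition of water hydrolyses F10 to iodotriol 9, which is acetylated at once as in step 5 to give 10.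

**Further compounds**

F1 | step 9 | 3-[3-methoxy-4-(methoxymethoxy)-5-(3-methylbut-2-enyl)phenyl]prop-2-ynal | O=CC#Cc1cc(OC)c(OCOC)c(CC=C(C)C)c1
F2 | step 9 | [2,4,6-tris(methoxymethoxy)-3,5-bis(3-methylbut-2-enyl)phenyl]lithium | COCOc1c([Li])c(OCOC)c(CC=C(C)C)c(OCOC)c1CC=C(C)C
F3 | step 9 | racemic 3-[3-methoxy-4-(methoxymethoxy)-5-(3-methylbut-2-enyl)phenyl]-1-[2,4,6-tris(methoxymethoxy)-3,5-bis(3-methylbut-2-enyl)phenyl]prop-2-yn-1-ol | COCOc1c(C(O)C#Cc2cc(OC)c(OCOC)c(CC=C(C)C)c2)c(OCOC)c(CC=C(C)C)c(OCOC)c1CC=C(C)C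
F4 | step 9 | 3-[3-methoxy-4-(methoxymethoxy)-5-(3-methylbut-2-enyl)phenyl]-1-[2,4,6-tris(methoxymethoxy)-3,5-bis(3-methylbut-2-enyl)phenyl]prop-2-yn-1-one | COCOc1c(C(=O)C#Cc2cc(OC)c(OCOC)c(CC=C(C)C)c2)c(OCOC)c(CC=C(C)C)c(OCOC)c1CC=C(C)C
F5 | step 9 | 3-(diethylamino)-3-[3-methoxy-4-(methoxymethoxy)-5-(3-methylbut-2-enyl)phenyl]-1-[2,4,6-tris(methoxymethoxy)-3,5-bis(3-methylbut-2-enyl)phenyl]prop-2-en-1-one (alkene geometry as formed) | COCOc1c(C(=O)C=C(N(CC)CC)c2cc(OC)c(OCOC)c(CC=C(C)C)c2)c(OCOC)c(CC=C(C)C)c(OCOC)c1CC=C(C)C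
F6 | step 9 | 5,7-dihydroxy-2-[4-hydroxy-3-methoxy-5-(3-methylbut-2-enyl)phenyl]-6,8-bis(3-methylbut-2-enyl)chromen-4-one | COc1cc(-c2cc(=O)c3c(O)c(CC=C(C)C)c(O)c(CC=C(C)C)c3o2)cc(CC=C(C)C)c1O
F7 | step 11 | racemic 5,7-bis(methoxymethoxy)-2-[3-methoxy-4-(methoxymethoxy)-5-(3-methylbut-2-enyl)phenyl]-6,8-bis(3-methylbut-2-enyl)chroman-4-one | COCOc1c(OC)cc(C2CC(=O)c3c(OCOC)c(CC=C(C)C)c(OCOC)c(CC=C(C)C)c3O2)cc1CC=C(C)C
F8 | step 11 | (2R,4R)-5,7-bis(methoxymethoxy)-2-[3-methoxy-4-(methoxymethoxy)-5-(3-methylbut-2-enyl)phenyl]-6,8-bis(3-methylbut-2-enyl)chroman-4-ol | COCOc1c(OC)cc([C@H]2C[C@@H](O)c3c(OCOC)c(CC=C(C)C)c(OCOC)c(CC=C(C)C)c3O2)cc1CC=C(C)C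
F9 | step 5 | 2-iodo-1,3,5-tris(methoxymethoxy)-4,6-bis(3-methylbut-2-enyl)benzene | COCOc1c(I)c(OCOC)c(CC=C(C)C)c(OCOC)c1CC=C(C)C
F10 | step 5 | 2-iodo-4,6-bis(3-methylbut-2-enyl)-1,3,5-tris(trimethylsilyloxy)benzene | C[Si](C)(C)Oc1c(I)c(O[Si](C)(C)C)c(CC=C(C)C)c(O[Si](C)(C)C)c1CC=C(C)C
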